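**Retrosynthetic overview**
- The C20 aldehyde, C19 acid, 3β-OH and 12α-OH are set late: nitrile reduction, hydride reduction of a 3,12-diketone, and C–H oxidation of the C20 methyl from the 19-alcohol (nitrite photolysis).
- Ring B (five-membered) comes from photochemical Wolff contraction of a 6-diazo-7-oxo-ent-kaurane.
- Rings C and D and the C8 quaternary centre form together in one intramolecular palladium–trimethylenemethane [3+2] cycloaddition onto a 7-oxo-8(17)-ene decalin.
- The cycloaddition precursor comes from a C12 aldehyde and a vinyl iodide (made from propargyl alcohol) by Nozaki–Hiyama–Kishi coupling.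
- The aldehyde comes from andrographolide, which supplies rings A and B and C4, C5, C9 and C10. Ring order: A and B bought, then C and D (cycloaddition), then B contracted from six to five.

Assumption: the C12 carbinol made in step 7 is carried as a roughly 1:1 epimer pair (C12 left unassigned in the SMILES) until step 15 erases it; step 17 then sets it. Gibberellane/kaurane atom numbering is used throughout. The route has not been run; each step rests on analogy.

Step 1
Reactants: 1 andrographolide
Product: 2 andrographolide 3,19-acetonide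
Conditions: Me2C(OMe)2, PPTS, acetone/toluene, 40 °C
Reagents that add atoms: 2,2-dimethoxypropane, COC(C)(C)OC
Why: Acid-catalysed transketalisation (acetonide formation) ties the 1,3-related 3-OH and 19-OH into a six-membered acetal; no stereocentre changes.

Step 2
Reactants: 2 andrographolide 3,19-acetonide
Product: 3 C12 aldehyde (3,19-acetonide of the 8(17)-methylene trans-decalin carrying CH2CHO at C9)
Conditions: KMnO4, MgSO4, acetone/H2O, −10 °C
Reagents that add atoms: potassium permanganate, [K+].[O-][Mn](=O)(=O)=O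
Why: Permanganate oxidative alkene cleavage is fastest at the electron-poor conjugated C12=C13 bond, so the isolated 8(17)-methylene survives at low temperature.

Step 3
Reactants: 3 C12 aldehyde
Product: 4 7-hydroxy aldehyde (axial 7-OH on the face opposite the C10 methyl)
Conditions: SeO2 (0.5 equiv), t-BuOOH, CH2Cl2, 0 °C to rt
Reagents that add atoms: selenium dioxide, O=[Se]=O (catalytic oxygen carrier); tert-butyl hydroperoxide, CC(C)(C)OO (terminal oxygen source)
Why: Riley allylic oxidation (ene reaction then [2,3]-shift) hydroxylates the allylic CH2 of the 1,1-disubstituted alkene axially at C7; this centre is erased in step 4.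

Step 4
Reactants: 4 7-hydroxy aldehyde
Product: 5 7-oxo-8(17)-ene aldehyde (exocyclic enone)
Conditions: Dess–Martin periodinane, NaHCO3, CH2Cl2, 0 °C
Reagents that add atoms: none
Why: Dess–Martin oxidation of the allylic alcohol gives the α-methylene ketone under buffered, non-basic conditions that spare the aldehyde and avoid alkene isomerisation.

Step 5
Reactants: 6 propargyl alcohol
Product: 7 (E)-3-iodo-2-[(trimethylsilyl)methyl]prop-2-en-1-ol
Conditions: Me3SiCH2MgCl (2.5 equiv), CuI (10 mol%), THF, −10 °C to rt; then I2, −78 to 0 °C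
Reagents that add atoms: (trimethylsilyl)methylmagnesium chloride, C[Si](C)(C)C[Mg]Cl; iodine, II
Why: Copper-catalysed anti-carbomagnesiation of the propargylic alkoxide (magnesium chelated cis to CH2O) followed by iodinolysis with retention gives the vinyl iodide as one isomer.

Step 6
Reactants: 7 (E)-3-iodo-2-[(trimethylsilyl)methyl]prop-2-en-1-ol
Product: 8 (E)-3-iodo-2-[(trimethylsilyl)methyl]allyl acetate
Conditions: Ac2O, pyridine, DMAP (cat.), CH2Cl2, 0 °C
Reagents that add atoms: acetic anhydride, CC(=O)OC(C)=O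
Why: O-Acetylation (acyl transfer) installs the allylic leaving group needed for π-allyl formation in step 9.

Step 7
Reactants: 5 7-oxo-8(17)-ene aldehyde; 8 (E)-3-iodo-2-[(trimethylsilyl)methyl]allyl acetate
Product: 9 C12 allylic alcohol carrying the C13=C16(CH2OAc)(CH2SiMe3) unit (C12 epimers)
Conditions: CrCl2 (4 equiv), NiCl2 (2 mol%), DMF, rt
Reagents that add atoms: none
Why: Nozaki–Hiyama–Kishi coupling: the alkenylchromium species (nickel-catalysed insertion of divalent chromium into C–I) adds only to the aldehyde and tolerates enone, acetate and allylsilane; C12 forms without control and is reset in step 17.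

Step 8
Reactants: 9 C12 allylic alcohol
Product: 10 C12 TBS ether (C12 epimers)
Conditions: TBSCl, imidazole, DMF, rt
Reagents that add atoms: tert-butyldimethylsilyl chloride, CC(C)(C)[Si](C)(C)Cl
Why: Silyl ether formation masks the allylic alcohol so it cannot ionise or O-alkylate the π-allyl intermediate of step 9.

Step 9
Reactants: 10 C12 TBS ether
Product: 11 7-oxo-ent-kaur-16-ene (3,19-acetonide, 12-OTBS)
Conditions: Pd(OAc)2 (10 mol%), P(Oi-Pr)3 (60 mol%), THF, 65 °C, 0.01 M
Reagents that add atoms: none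
Why: Intramolecular palladium–trimethylenemethane [3+2] cycloaddition: zerovalent palladium ionises the allylic acetate, acetate removes silicon, the substituted terminus C13 adds to the enone CH2 (which becomes C14), and the C8 enolate closes on the π-allyl terminus from the β face, anti to the axial C10 methyl; this forms rings C and D and the C8 quaternary centre, and C13 follows from the bridged geometry.

Step 10
Reactants: 11 7-oxo-ent-kaur-16-ene
Product: 13 6-diazo-7-ketone, via C6-trifluoroacetyl ketone 12 (not isolated)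
Conditions: LiN(SiMe3)2, THF, −78 °C; CF3CO2CH2CF3; then MsN3, Et3N, H2O, MeCN, rt
Reagents that add atoms: methanesulfonyl azide, CS(=O)(=O)N=[N+]=[N-]; 2,2,2-trifluoroethyl trifluoroacetate, O=C(OCC(F)(F)F)C(F)(F)F (its CF3CO group is carried only by 12)
Why: Detrifluoroacetylative diazo transfer (Regitz-type): C6 is the only enolisable position of the C7 ketone because C8 is quaternary, so the transfer is regiospecific.

Step 11
Reactants: 13 6-diazo-7-ketone
Product: 15 ring-B-contracted 2-(trimethylsilyl)ethyl ent-gibberell-16-en-7-oate (3,19-acetonide, 12-OTBS), via ketene 14 (not isolated)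
Conditions: hν (Hg lamp, Pyrex), Me3SiCH2CH2OH (10 equiv), THF, rt; then DBU (0.2 equiv), rt
Reagents that add atoms: 2-(trimethylsilyl)ethanol, OCC[Si](C)(C)C
Why: Photochemical Wolff rearrangement: the C7–C8 bond migrates to the C6 carbene, contracting ring B to a ketene that the alcohol traps; DBU equilibrates C6 to the more stable β-ester, away from the α face crowded by C14, C19 and C20.

Step 12
Reactants: 15 ring-contracted ester acetonide
Product: 16 3α,19-diol (12-OTBS, C7 2-(trimethylsilyl)ethyl ester)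
Conditions: PPTS, MeOH, 40 °C
Reagents that add atoms: none
Why: Mild acid-catalysed transacetalisation removes the acetonide while the hindered secondary TBS ether survives.

Step 13
Reactants: 16 3α,19-diol
Product: 19 C20 aldoxime (19-OH and 3α-OH free), via 19-nitrite ester 17 (not isolated), via C20-nitroso compound 18 (not isolated)
Conditions: NOCl (1.1 equiv), pyridine, −30 °C; then hν (Hg lamp, Pyrex), benzene, 10 °C; then i-PrOH, 60 °C
Reagents that add atoms: nitrosyl chloride, O=NCl
Why: Barton nitrite photolysis: the primary 19-OH is nitrosated preferentially, O–N homolysis gives the 19-alkoxyl radical, which abstracts hydrogen from the 1,3-diaxial C20 methyl (the competing C2–H and C6–H sites are deactivated by the C3 oxygen and the C7 ester); NO recombination and tautomerisation give the oxime.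

Step 14
Reactants: 19 C20 aldoxime
Product: 20 3α,12,19-triol oxime (C12 epimers)
Conditions: HF·pyridine, THF, 0 °C to rt
Reagents that add atoms: none
Why: Fluoride-mediated desilylation frees 12-OH; the 2-(trimethylsilyl)ethyl ester is stable to buffered HF·pyridine.

Step 15
Reactants: 20 triol oxime
Product: 21 3,12-dioxo-19-al-20-nitrile
Conditions: (COCl)2, DMSO, CH2Cl2, −78 °C; then Et3N, −78 °C to rt
Reagents that add atoms: none
Why: Swern oxidation: the activated sulfoxide oxidises both secondary alcohols and the primary alcohol and dehydrates the aldoxime to the nitrile; this erases the uncontrolled C12 centre and the C3 centre that must be inverted, giving one compound.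

Step 16
Reactants: 21 3,12-dioxo-19-al-20-nitrile
Product: 22 3,12-dioxo-20-nitrile-19-oic acid
Conditions: NaClO2, NaH2PO4, 2-methyl-2-butene, t-BuOH/H2O, rt
Reagents that add atoms: sodium chlorite, [Na+].[O-]Cl=O
Why: Pinnick oxidation converts the neopentyl aldehyde to the acid without touching ketones, nitrile or the alkene (hypochlorite is scavenged).

Step 17
Reactants: 22 3,12-dioxo-20-nitrile-19-oic acid
Product: 23 3β,12α-dihydroxy-20-nitrile-19-oic acid (C7 2-(trimethylsilyl)ethyl ester)
Conditions: LiBH(s-Bu)3 (4 equiv), THF, −78 °C; aq. HCl work-up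
Reagents that add atoms: none
Why: Bulky-borohydride reduction attacks both ring ketones equatorially to give the axial alcohols: 3β-OH, and 12α-OH because the α face at C12 is blocked by the 1,3-diaxial C10 centre so hydride enters from the β face; nitrile and ester are untouched at −78 °C.

Step 18
Reactants: 23 3β,12α-dihydroxy-20-nitrile-19-oic acid ester
Product: 24 3β,12α-dihydroxy-20-nitrile-7,19-dioic acid
Conditions: Bu4NF, THF, rt
Reagents that add atoms: none
Why: Fluoride-induced β-fragmentation of the 2-(trimethylsilyl)ethyl ester frees the C7 acid under non-hydrolytic conditions.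

Step 19
Reactants: 24 3β,12α-dihydroxy-20-nitrile-7,19-dioic acid
Product: 25 CNP0218328.1 (3β,12α-dihydroxy-20-oxo-ent-gibberell-16-ene-7,19-dioic acid)
Conditions: i-Bu2AlH (8 equiv), CH2Cl2, −78 to −40 °C; aq. KNaC4H4O6 (potassium sodium tartrate), then 1 M HCl
Reagents that add atoms: water, O
Why: Partial hydride reduction of the nitrile to the N-aluminoimine (acids and alcohols are first converted to unreactive aluminium salts), hydrolysed to the aldehyde on acidic work-up.

**Compound list**
1 | andrographolide | C[C@@]12CC[C@H]([C@@]([C@H]1CCC(=C)[C@H]2C/C=C/3\[C@@H](COC3=O)O)(C)CO)O | starting material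
2 | andrographolide 3,19-acetonide | C[C@@]12CC[C@H]3OC(C)(C)OC[C@]3([C@H]1CCC(=C)[C@H]2C/C=C/4\[C@@H](COC4=O)O)C | intermediate
3 | C12 aldehyde (13,14,15,16-tetranor-ent-labd-8(17)-en-12-al 3,19-acetonide) | C[C@@]12CC[C@H]3OC(C)(C)OC[C@]3([C@H]1CCC(=C)[C@H]2CC=O)C | intermediate
4 | 7-hydroxy aldehyde (axial 7-OH, anti to C20) | C[C@@]12CC[C@H]3OC(C)(C)OC[C@]3([C@H]1C[C@H](O)C(=C)[C@H]2CC=O)C | intermediate
5 | 7-oxo-8(17)-ene aldehyde | C[C@@]12CC[C@H]3OC(C)(C)OC[C@]3([C@H]1CC(=O)C(=C)[C@H]2CC=O)C | intermediate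
6 | propargyl alcohol | C#CCO | starting material
7 | (E)-3-iodo-2-[(trimethylsilyl)methyl]prop-2-en-1-ol | OC/C(C[Si](C)(C)C)=C\I | intermediate
8 | (E)-3-iodo-2-[(trimethylsilyl)methyl]allyl acetate | CC(=O)OC/C(C[Si](C)(C)C)=C\I | intermediate
9 | C12 allylic alcohol, cycloaddition precursor (C12 epimers) | C[C@@]12CC[C@H]3OC(C)(C)OC[C@]3([C@H]1CC(=O)C(=C)[C@H]2CC(O)/C=C(\COC(C)=O)C[Si](C)(C)C)C | intermediate
10 | C12 TBS ether (C12 epimers) | C[C@@]12CC[C@H]3OC(C)(C)OC[C@]3([C@H]1CC(=O)C(=C)[C@H]2CC(O[Si](C)(C)C(C)(C)C)/C=C(\COC(C)=O)C[Si](C)(C)C)C | intermediate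
11 | 7-oxo-ent-kaur-16-ene, 3,19-acetonide, 12-OTBS (C12 epimers) | C=C1C[C@]23C[C@H]1C(O[Si](C)(C)C(C)(C)C)C[C@H]2[C@]1(C)CC[C@H]4OC(C)(C)OC[C@@]4(C)[C@H]1CC3=O | intermediate
12 | C6-trifluoroacetyl ketone | C=C1C[C@]23C[C@H]1C(O[Si](C)(C)C(C)(C)C)C[C@H]2[C@]1(C)CC[C@H]4OC(C)(C)OC[C@@]4(C)[C@H]1C(C(=O)C(F)(F)F)C3=O | intermediate (not isolated)
13 | 6-diazo-7-ketone | C=C1C[C@]23C[C@H]1C(O[Si](C)(C)C(C)(C)C)C[C@H]2[C@]1(C)CC[C@H]4OC(C)(C)OC[C@@]4(C)[C@H]1C(=[N+]=[N-])C3=O | intermediate
14 | ring-contracted ketene | C=C1C[C@]23C[C@H]1C(O[Si](C)(C)C(C)(C)C)C[C@H]2[C@]1(C)CC[C@H]4OC(C)(C)OC[C@@]4(C)[C@H]1C3=C=O | intermediate (not isolated)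
15 | 2-(trimethylsilyl)ethyl ent-gibberell-16-en-7-oate, 3,19-acetonide, 12-OTBS | C=C1C[C@]23C[C@H]1C(O[Si](C)(C)C(C)(C)C)C[C@H]2[C@]1(C)CC[C@H]4OC(C)(C)OC[C@@]4(C)[C@H]1[C@@H]3C(=O)OCC[Si](C)(C)C | intermediate
16 | 3α,19-diol (12-OTBS, C7 ester) | C=C1C[C@]23C[C@H]1C(O[Si](C)(C)C(C)(C)C)C[C@H]2[C@]1(C)CC[C@@H](O)[C@@](C)(CO)[C@H]1[C@@H]3C(=O)OCC[Si](C)(C)C | intermediate
17 | 19-nitrite ester | C=C1C[C@]23C[C@H]1C(O[Si](C)(C)C(C)(C)C)C[C@H]2[C@]1(C)CC[C@@H](O)[C@@](C)(CON=O)[C@H]1[C@@H]3C(=O)OCC[Si](C)(C)C | intermediate (not isolated)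
18 | C20-nitroso compound | C=C1C[C@]23C[C@H]1C(O[Si](C)(C)C(C)(C)C)C[C@H]2[C@]1(CN=O)CC[C@@H](O)[C@@](C)(CO)[C@H]1[C@@H]3C(=O)OCC[Si](C)(C)C | intermediate (not isolated)
19 | C20 aldoxime (3α,19-diol, 12-OTBS) | C=C1C[C@]23C[C@H]1C(O[Si](C)(C)C(C)(C)C)C[C@H]2[C@]1(C=NO)CC[C@@H](O)[C@@](C)(CO)[C@H]1[C@@H]3C(=O)OCC[Si](C)(C)C | intermediate
20 | 3α,12,19-triol oxime (C12 epimers) | C=C1C[C@]23C[C@H]1C(O)C[C@H]2[C@]1(C=NO)CC[C@@H](O)[C@@](C)(CO)[C@H]1[C@@H]3C(=O)OCC[Si](C)(C)C | intermediate
21 | 3,12-dioxo-19-al-20-nitrile | C=C1C[C@]23C[C@H]1C(=O)C[C@H]2[C@]1(C#N)CCC(=O)[C@@](C)(C=O)[C@H]1[C@@H]3C(=O)OCC[Si](C)(C)C | intermediate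
22 | 3,12-dioxo-20-nitrile-19-oic acid | C=C1C[C@]23C[C@H]1C(=O)C[C@H]2[C@]1(C#N)CCC(=O)[C@@](C)(C(=O)O)[C@H]1[C@@H]3C(=O)OCC[Si](C)(C)C | intermediate
23 | 3β,12α-dihydroxy-20-nitrile-19-oic acid, C7 2-(trimethylsilyl)ethyl ester | C=C1C[C@]23C[C@H]1[C@@H](O)C[C@H]2[C@]1(C#N)CC[C@H](O)[C@@](C)(C(=O)O)[C@H]1[C@@H]3C(=O)OCC[Si](C)(C)C | intermediate
24 | 3β,12α-dihydroxy-20-nitrile-7,19-dioic acid | C=C1C[C@]23C[C@H]1[C@@H](O)C[C@H]2[C@]1(C#N)CC[C@H](O)[C@@](C)(C(=O)O)[C@H]1[C@@H]3C(=O)O | intermediate
25 | CNP0218328.1 | C=C1C[C@]23C[C@H]1[C@@H](O)C[C@H]2[C@]1(C=O)CC[C@H](O)[C@@](C)(C(=O)O)[C@H]1[C@@H]3C(=O)O | target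

**Totals**
Total step count: 19. Longest linear sequence: 17 steps (steps 1–4 and 7–19, from andrographolide); steps 5–6 make coupling partner 8.

**Steps most likely to fail, with fallbacks**

Step 13 (C20 C–H oxidation) is the weakest: the 19-alkoxyl radical reaches C20 only through a seven-membered transition state, and abstraction at C2 or C6 or loss of formaldehyde can compete. The fallback still relies on the same hydrogen transfer but changes the radical capture: from 16, PhI(OAc)2, I2, cyclohexane, hν gives the 20-iodo-19-alcohol F2 by iodine-atom transfer (ring closure to the ether is slow at the neopentyl carbon); Me3Sn–SnMe3, NO (1 atm), hν, benzene, then i-PrOH (radical nitrosation and tautomerisation) returns to the route at 19.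

Step 9 (bridged cycloaddition) has no close precedent for this tether geometry. The fallback is a stepwise annulation: from 10, EtAlCl2, CH2Cl2, −78 °C (intramolecular Hosomi–Sakurai 1,4-addition of the allylsilane γ-carbon C13 to the enone CH2) gives the ring-C-closed allylic acetate F1; Pd(PPh3)4, KOt-Bu, THF, rt (intramolecular Tsuji–Trost C-allylation of the thermodynamic C8 enolate) then closes ring D and returns to the route at 11.

Step 19 (nitrile reduction beside two free acids) risks over-reduction or an unreactive neopentyl nitrile. The fallback unveils the aldehyde one step earlier without a hydride: from 23, Raney Ni, NaH2PO2, pyridine/AcOH/H2O, 40 °C (hydrogen-transfer reduction to the imine with in situ hydrolysis, ester-tolerant) gives the aldehyde ester F3; Bu4NF, THF then frees the C7 acid and returns to the route at 25.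

**Further compounds**
F1 | step 9 | ring-C-closed Hosomi–Sakurai adduct, C13 bearing C(=CH2)CH2OAc, C8–H unassigned | C=C(COC(C)=O)[C@@H]1C(O[Si](C)(C)C(C)(C)C)C[C@H]2[C@]3(C)CC[C@H]4OC(C)(C)OC[C@@]4(C)[C@H]3CC(=O)C2C1
F2 | step 13 | 20-iodo-3α,19-diol (12-OTBS, C7 ester) | C=C1C[C@]23C[C@H]1C(O[Si](C)(C)C(C)(C)C)C[C@H]2[C@]1(CI)CC[C@@H](O)[C@@](C)(CO)[C@H]1[C@@H]3C(=O)OCC[Si](C)(C)C
F3 | step 19 | 3β,12α-dihydroxy-20-oxo-19-oic acid, C7 2-(trimethylsilyl)ethyl ester | C=C1C[C@]23C[C@H]1[C@@H](O)C[C@H]2[C@]1(C=O)CC[C@H](O)[C@@](C)(C(=O)O)[C@H]1[C@@H]3C(=O)OCC[Si](C)(C)C
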